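The furofuran core is cut at four bonds at once: C8–C9, C8'–C9', O7'–C9 and O7–C9'. The feature used: in the two fused tetrahydrofuran rings C9 and C9' are lone carbons, each spanning from a benzylic oxygen (O7', O7) to a ring-fusion carbon (C8, C8'), so both can be carbon monoxide. One palladium-catalysed oxidative double carbonylation of (7R,7'R)-E-1,4-diarylbut-2-ene-1,4-diol 11 (syringyl ring C as TIPS ether, guaiacyl ring B as TBS ether) should add both carbonyls syn across C8=C8', close both lactones and set C8 and C8' in bislactone 13. Reduction and ether closure give the furofuran; ring A with C7''–C9'' is joined to O4' by an Evans syn aldol.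

Key step: step 7

Numbering: ring C (syringyl)–C7–C8–C9; ring B (central guaiacyl)–C7'–C8'–C9'; ring A (terminal guaiacyl)–C7''–C8''–C9''. The target reads 7R,8S,7'R,8'S (both aryl groups exo) and 7''S,8''S (threo).

Descriptor note: the arrangement in space at C7 and C7' does not change after steps 3 and 5; only the label does. It is S in 7 and 10, where the substituted alkynyl branch outranks aryl, and R in 8, 11 and all later compounds. C8 and C8' are R in 13 and S from 14 on, again only through ranking.

Assumption: the zinc catalyst from Me2Zn and (R,R)-ProPhenol, 2,6-bis{[(2R)-2-(hydroxydiphenylmethyl)pyrrolidin-1-yl]methyl}-4-methylphenol, is taken to deliver alkynyl groups to the Re face of aryl aldehydes. A Mosher ester analysis of 7 would decide this, and the antipodal ligand would be used in steps 3 and 5 if the sense were opposite.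

Step 1
Reactants: 1 syringaldehyde
Product: 2 3,5-dimethoxy-4-(triisopropylsilyloxy)benzaldehyde
Conditions: TIPSCl, imidazole, DMF, rt to 40 °C
Reagents that add atoms: triisopropylsilyl chloride, CC(C)[Si](Cl)(C(C)C)C(C)C
Why: Imidazole-promoted silylation of the phenol; the bulky TIPS group between two methoxy groups is chosen to outlast every later hydride, base and the first fluoride treatment.

Step 2
Reactants: 3 vanillin
Product: 4 4-(tert-butyldimethylsilyloxy)-3-methoxybenzaldehyde
Conditions: TBSCl, imidazole, DMF, rt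
Reagents that add atoms: tert-butyldimethylsilyl chloride, CC(C)(C)[Si](C)(C)Cl
Why: Imidazole-promoted silylation of the phenol; the TBS ether is the deliberately more labile partner of the TIPS ether, and 4 serves twice, as ring B in step 5 and as ring A in step 13.

Step 3
Reactants: 2 3,5-dimethoxy-4-(triisopropylsilyloxy)benzaldehyde; 5 trimethylsilylacetylene
Product: 7 (S)-1-[3,5-dimethoxy-4-(triisopropylsilyloxy)phenyl]-3-(trimethylsilyl)prop-2-yn-1-ol, via methylzinc trimethylsilylacetylide 6 (not isolated)
Conditions: 5 (3 equiv), Me2Zn (3 equiv), (R,R)-ProPhenol (10 mol %), Ph3PO (20 mol %), toluene, 0 °C; aq NH4Cl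
Reagents that add atoms: trimethylsilylacetylene (5), C#C[Si](C)(C)C
Why: Catalytic asymmetric alkynylzinc addition to an aryl aldehyde, in which the dinuclear zinc–ProPhenol catalyst holds aldehyde and acetylide on neighbouring zinc atoms and should send the alkynyl group to the Re face, which sets C7.

Step 4
Reactants: 7 (S)-silylalkynyl carbinol
Product: 8 (R)-1-[3,5-dimethoxy-4-(triisopropylsilyloxy)phenyl]prop-2-yn-1-ol
Conditions: AgNO3 (10 mol %), CH2Cl2/MeOH/H2O, rt
Reagents that add atoms: none
Why: Silver-catalysed protiodesilylation of the C(sp)–SiMe3 bond, which leaves O–Si bonds alone, so the aryl TIPS ether that carbonate in methanol could erode is not at risk and C7 is untouched.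

Step 5
Reactants: 8 (R)-terminal alkynyl carbinol; 4 4-(tert-butyldimethylsilyloxy)-3-methoxybenzaldehyde
Product: 10 (1S,4S)-1-[4-(tert-butyldimethylsilyloxy)-3-methoxyphenyl]-4-[3,5-dimethoxy-4-(triisopropylsilyloxy)phenyl]but-2-yne-1,4-diol, via O,C-bis(methylzinc) derivative 9 (not isolated)
Conditions: 8, Me2Zn (2.2 equiv), (R,R)-ProPhenol (20 mol %), Ph3PO (40 mol %), toluene, rt; then 4 (1.3 equiv), 0 °C; aq NH4Cl; chromatography on Et3N-washed silica
Reagents that add atoms: none
Why: The same asymmetric alkynylzinc addition, with the carbinol of 8 masked in the flask as a methylzinc alkoxide (the kind of species every turnover produces anyway); catalyst control sets C7' by Re-face attack, and the unlike diastereomer, which carries off most of the minor enantiomer of 8, is removed by chromatography.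

Step 6
Reactants: 10 (S,S)-ynediol
Product: 11 (1R,4R,2E)-1-[4-(tert-butyldimethylsilyloxy)-3-methoxyphenyl]-4-[3,5-dimethoxy-4-(triisopropylsilyloxy)phenyl]but-2-ene-1,4-diol
Conditions: NaAlH2(OCH2CH2OMe)2 (Red-Al, 3.5 equiv), THF, −20 to 0 °C; aq potassium sodium tartrate
Reagents that add atoms: none
Why: Alkoxide-directed trans-hydroalumination of a propargylic alcohol followed by protonolysis gives the E-alkene only, breaks no bond at C7 or C7' and at this temperature should spare the aryl silyl ethers.

Step 7
Reactants: 11 (R,R)-E-enediol; 12 carbon monoxide (two equivalents)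
Product: 13 exo,exo-bislactone (3R,3aR,6R,6aR)-3-[4-(tert-butyldimethylsilyloxy)-3-methoxyphenyl]-6-[3,5-dimethoxy-4-(triisopropylsilyloxy)phenyl]tetrahydrofuro[3,4-c]furan-1,4-dione
Conditions: Pd(OAc)2 (10 mol %), 1,4-benzoquinone (1.5 equiv), CO (4 bar), NaOAc (0.5 equiv), 4 Å MS, THF (0.02 M), 25 °C
Reagents that add atoms: carbon monoxide (12), [C-]#[O+]
Why: Proposed new method: acetate-assisted attack of one carbinol (say O7'–H) on CO bound to divalent palladium gives an alkoxycarbonylpalladium unit whose carbonyl carbon C9 migrates to C8 while the metal goes to C8' on the same face, CO then enters the C8'–Pd bond, O7–H takes up the acyl carbon C9', and the zerovalent palladium released is returned to the divalent state by benzoquinone and the two protons set free. The closest known reactions are the syn bis-alkoxycarbonylation of 1,2-disubstituted alkenes with divalent palladium and benzoquinone, the lactone-forming dicarbonylation of but-3-en-1-ols and the endo-mode acylpalladation of 2-vinylaryl acylpalladium species, none of which has been shown on an allylic 1,4-enediol. The first lactone (O7'–C9–C8–C8'–C7') closes in a 5-endo-trig migratory insertion, the strained and probably limiting event that needs labile sites on the ligand-free metal, and the second (O7–C9'–C8'–C8–C7) closes by 5-exo-trig attack of oxygen on the acylpalladium carbon. C8 and C8' are fixed relative to each other by syn addition to the E-alkene, which after a turn of 120° about C8–C8' is exactly the cis ring fusion, and relative to C7 and C7' by the alkene face that is attacked. The face selectivity needed should come from the forming ring, which holds the C–O bond near the alkene plane so that in the R,R-diol both aryl rings lie on one face and both carbinol hydrogens on the other; metal and carbonyls should take the hydrogen-lined face and give the exo,exo isomer, whereas the other face would crowd both aryl groups into the concave side. Chemoselectivity over ionisation, transposition and oxidation of the carbinols is sought with a medium that holds no acid stronger than acetic acid and no external alcohol (an untethered, hydroxyl-directed addition through the hydrogen-eclipsed rotamer would take the wrong face), with CO pressure to outrun β-hydride loss, and with silyl rather than alkyl groups on the aryl oxygens, the TIPS ether being twisted out of conjugation by its two methoxy neighbours.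

Step 8
Reactants: 13 exo,exo-bislactone
Product: 14 (1R,2S,3S,4R)-1-[4-(tert-butyldimethylsilyloxy)-3-methoxyphenyl]-4-[3,5-dimethoxy-4-(triisopropylsilyloxy)phenyl]-2,3-bis(hydroxymethyl)butane-1,4-diol
Conditions: LiAlH4 (4 equiv), THF, 0 °C, short time; Na2SO4·10H2O quench
Reagents that add atoms: none
Why: Hydride reduction of both lactones to diols, the standard opening of 2,6-diaryl bislactones of this type, which breaks only the acyl C–O bonds so that C7, C8, C7' and C8' keep their configuration.

Step 9
Reactants: 14 tetraol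
Product: 16 (1R,3aS,4R,6aS)-1-[4-(tert-butyldimethylsilyloxy)-3-methoxyphenyl]-4-[3,5-dimethoxy-4-(triisopropylsilyloxy)phenyl]tetrahydro-1H,3H-furo[3,4-c]furan, via 9,9'-bis(methanesulfonate) 15 (not isolated)
Conditions: MsCl (2.2 equiv), pyridine/CH2Cl2, −20 °C; then 40 °C
Reagents that add atoms: none
Why: Selective sulfonylation of the two unhindered primary alcohols in the cold, then double intramolecular Williamson-type 5-exo-tet displacement (O7' at C9, O7 at C9') on warming, in which no bond to a stereocentre is broken; a stray benzylic sulfonate would ionise and be captured by the same partner to give the same exo,exo ether, because C8 and C8' dictate that outcome.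

Step 10
Reactants: 16 bis-silylated furofuran
Product: 17 4-{(1R,3aS,4R,6aS)-4-[3,5-dimethoxy-4-(triisopropylsilyloxy)phenyl]tetrahydro-1H,3H-furo[3,4-c]furan-1-yl}-2-methoxyphenol
Conditions: Bu4NF (1.0 equiv), AcOH (1.0 equiv), THF, −20 °C
Reagents that add atoms: none
Why: Fluoride cleavage of an aryl silyl ether under kinetic control: with one equivalent of buffered fluoride in the cold, the TBS group next to a single methoxy group should go well before the bulkier TIPS group flanked by two.

Step 11
Reactants: 18 (R)-4-benzyloxazolidin-2-one; 19 bromoacetyl bromide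
Product: 21 (R)-4-benzyl-3-(bromoacetyl)oxazolidin-2-one, via N-lithio oxazolidinone 20 (not isolated)
Conditions: n-BuLi (1.0 equiv), THF, −78 °C; BrCH2COBr, −78 to 0 °C
Reagents that add atoms: bromoacetyl bromide (19), BrCC(=O)Br
Why: N-Acylation of the lithiated oxazolidinone with an acid bromide, the standard entry to N-acyl Evans auxiliaries, in which the acyl bromide reacts far faster than the alkyl bromide.

Step 12
Reactants: 17 ring B phenol; 21 (R)-4-benzyl-3-(bromoacetyl)oxazolidin-2-one
Product: 22 aryloxyacetyl imide (17 carrying on O4' the group CH2C(=O)N of (R)-4-benzyloxazolidin-2-one)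
Conditions: K2CO3 (1.5 equiv), acetone, rt
Reagents that add atoms: none
Why: Williamson ether synthesis, in which the phenoxide displaces the strongly activated α-bromo imide at room temperature faster than it can attack either imide carbonyl, while carbonate in acetone leaves the hindered TIPS ether alone.

Step 13
Reactants: 22 aryloxyacetyl imide; 4 4-(tert-butyldimethylsilyloxy)-3-methoxybenzaldehyde
Product: 24 syn aldol adduct (R)-4-benzyl-3-[(2R,3S)-2-aryloxy-3-hydroxy-3-(4-tert-butyldimethylsilyloxy-3-methoxyphenyl)propanoyl]oxazolidin-2-one (aryloxy = O4' of the furofuran unit), via Z-dibutylboron enolate 23 (not isolated)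
Conditions: Bu2BOTf (1.2 equiv), Et3N (1.4 equiv), CH2Cl2, −78 to 0 °C; 4 (1.3 equiv), −78 to 0 °C; pH 7 buffer, MeOH, H2O2, 0 °C
Reagents that add atoms: none
Why: Evans syn aldol, in which the Z-boron enolate reacts through a closed Zimmerman–Traxler chair on the enolate face turned away from the benzyl group of the R auxiliary, which sets C8'' (R here, S after reduction) and C7'' (S), the threo pair of the target.

Step 14
Reactants: 24 syn aldol adduct
Product: 25 (7''S,8''S)-diol (target with TBS on the ring A phenol and TIPS on the ring C phenol)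
Conditions: LiBH4 (2.5 equiv), MeOH (2.5 equiv), THF, 0 °C
Reagents that add atoms: none
Why: Reductive removal of the auxiliary with LiBH4 (imide to primary alcohol), which is mild enough to avoid retro-aldol cleavage, touches no stereocentre and returns 18.

Step 15
Reactants: 25 bis-silylated diol
Product: 26 target CNP0255927.3
Conditions: Bu4NF (2.4 equiv), AcOH (2.4 equiv), THF, 0 °C to rt
Reagents that add atoms: none
Why: Global fluoride desilylation of the two remaining aryl silyl ethers, with acetic acid buffering so that the liberated 4-hydroxybenzyl alcohol of ring A does not lose hydroxide to a quinone methide and C7'' is not scrambled.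

Compound list
1 | syringaldehyde | COc1cc(C=O)cc(OC)c1O | starting material
2 | 3,5-dimethoxy-4-(triisopropylsilyloxy)benzaldehyde | COc1cc(C=O)cc(OC)c1O[Si](C(C)C)(C(C)C)C(C)C | intermediate
3 | vanillin | COc1cc(C=O)ccc1O | starting material
4 | 4-(tert-butyldimethylsilyloxy)-3-methoxybenzaldehyde | COc1cc(C=O)ccc1O[Si](C)(C)C(C)(C)C | intermediate
5 | trimethylsilylacetylene | C#C[Si](C)(C)C | starting material
6 | methylzinc trimethylsilylacetylide | C[Zn]C#C[Si](C)(C)C | intermediate (not isolated)
7 | (S)-1-[3,5-dimethoxy-4-(triisopropylsilyloxy)phenyl]-3-(trimethylsilyl)prop-2-yn-1-ol | C[Si](C)(C)C#C[C@@H](O)c1cc(OC)c(O[Si](C(C)C)(C(C)C)C(C)C)c(OC)c1 | intermediate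
8 | (R)-1-[3,5-dimethoxy-4-(triisopropylsilyloxy)phenyl]prop-2-yn-1-ol | C#C[C@@H](O)c1cc(OC)c(O[Si](C(C)C)(C(C)C)C(C)C)c(OC)c1 | intermediate
9 | O,C-bis(methylzinc) derivative of 8 | C[Zn]C#C[C@@H](O[Zn]C)c1cc(OC)c(O[Si](C(C)C)(C(C)C)C(C)C)c(OC)c1 | intermediate (not isolated)
10 | (1S,4S)-ynediol | CC(C)(C)[Si](C)(C)Oc1ccc([C@H](O)C#C[C@@H](O)c2cc(OC)c(O[Si](C(C)C)(C(C)C)C(C)C)c(OC)c2)cc1OC | intermediate
11 | (1R,4R,2E)-enediol | CC(C)(C)[Si](C)(C)Oc1ccc([C@H](O)/C=C/[C@@H](O)c2cc(OC)c(O[Si](C(C)C)(C(C)C)C(C)C)c(OC)c2)cc1OC | intermediate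
12 | carbon monoxide | [C-]#[O+] | starting material
13 | exo,exo-bislactone (3R,3aR,6R,6aR) | CC(C)(C)[Si](C)(C)Oc1ccc([C@@H]2OC(=O)[C@@H]3[C@H]2C(=O)O[C@H]3c2cc(OC)c(O[Si](C(C)C)(C(C)C)C(C)C)c(OC)c2)cc1OC | intermediate
14 | (7R,8S,7'R,8'S)-tetraol | OC[C@@H]([C@@H](O)c1cc(OC)c(O[Si](C(C)C)(C(C)C)C(C)C)c(OC)c1)[C@H]([C@@H](O)c1ccc(O[Si](C)(C)C(C)(C)C)c(OC)c1)CO | intermediate
15 | 9,9'-bis(methanesulfonate) of 14 | CS(=O)(=O)OC[C@@H]([C@@H](O)c1cc(OC)c(O[Si](C(C)C)(C(C)C)C(C)C)c(OC)c1)[C@H]([C@@H](O)c1ccc(O[Si](C)(C)C(C)(C)C)c(OC)c1)COS(C)(=O)=O | intermediate (not isolated)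
16 | exo,exo-furofuran, ring B TBS ether, ring C TIPS ether | CC(C)(C)[Si](C)(C)Oc1ccc([C@@H]2OC[C@@H]3[C@H]2CO[C@H]3c2cc(OC)c(O[Si](C(C)C)(C(C)C)C(C)C)c(OC)c2)cc1OC | intermediate
17 | furofuran with free ring B phenol | Oc1ccc([C@@H]2OC[C@@H]3[C@H]2CO[C@H]3c2cc(OC)c(O[Si](C(C)C)(C(C)C)C(C)C)c(OC)c2)cc1OC | intermediate
18 | (R)-4-benzyloxazolidin-2-one | O=C1N[C@H](Cc2ccccc2)CO1 | starting material
19 | bromoacetyl bromide | BrCC(=O)Br | starting material
20 | N-lithio-(R)-4-benzyloxazolidin-2-one | [Li]N1[C@H](Cc2ccccc2)COC1=O | intermediate (not isolated)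
21 | (R)-4-benzyl-3-(bromoacetyl)oxazolidin-2-one | O=C(CBr)N1[C@H](Cc2ccccc2)COC1=O | intermediate
22 | aryloxyacetyl imide | O=C(COc1ccc([C@@H]2OC[C@@H]3[C@H]2CO[C@H]3c2cc(OC)c(O[Si](C(C)C)(C(C)C)C(C)C)c(OC)c2)cc1OC)N1[C@H](Cc2ccccc2)COC1=O | intermediate
23 | Z-dibutylboron enolate of 22 | CCCCB(CCCC)O/C(=C\Oc1ccc([C@@H]2OC[C@@H]3[C@H]2CO[C@H]3c2cc(OC)c(O[Si](C(C)C)(C(C)C)C(C)C)c(OC)c2)cc1OC)N1[C@H](Cc2ccccc2)COC1=O | intermediate (not isolated)
24 | (2R,3S)-syn aldol adduct | COc1cc([C@H](O)[C@H](C(=O)N5[C@H](Cc6ccccc6)COC5=O)Oc2ccc([C@@H]3OC[C@@H]4[C@H]3CO[C@H]4c3cc(OC)c(O[Si](C(C)C)(C(C)C)C(C)C)c(OC)c3)cc2OC)ccc1O[Si](C)(C)C(C)(C)C | intermediate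
25 | (7''S,8''S)-diol, ring A TBS ether, ring C TIPS ether | COc1cc([C@H](O)[C@H](CO)Oc2ccc([C@@H]3OC[C@@H]4[C@H]3CO[C@H]4c3cc(OC)c(O[Si](C(C)C)(C(C)C)C(C)C)c(OC)c3)cc2OC)ccc1O[Si](C)(C)C(C)(C)C | intermediate
26 | CNP0255927.3 | COc1cc([C@H](O)[C@H](CO)Oc2ccc([C@@H]3OC[C@@H]4[C@H]3CO[C@H]4c3cc(OC)c(O)c(OC)c3)cc2OC)ccc1O | target

Total step count: 15. Longest linear sequence: 13 (steps 1, 3–10 and 12–15, from syringaldehyde).

Steps most likely to fail

**Step 7 (new method).**
- The endo insertion may not take place at all, so that the metal is reduced and precipitates or turns to oxidising the carbinols.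
- The electron-rich allylic benzylic carbinols may ionise or be transposed.
- The two alkene faces may be poorly distinguished.

The fallback uses only known chemistry and no carbonylation: a conjugate addition–aldol sequence on a chiral butenolide. It sets out from 4 and 2 and comes back to the route at 16. Aldehyde 4 is turned with PhSH and BF3·OEt2 (CH2Cl2, 0 °C) into the bis(phenylthio)acetal F1. Its lithio derivative (n-BuLi, THF, −78 °C) adds 1,4 to commercial (5S)-5-(d-menthyloxy)furan-2(5H)-one, O=C1C=C[C@@H](O[C@H]2C[C@@H](C)CC[C@@H]2C(C)C)O1, anti to the menthyloxy group. The lactone enolate is trapped in the same flask with 2, anti to the new substituent, to give the trans,trans-lactone F2 with C8' and C8 in the sense of the target. HgO and BF3·OEt2 in aqueous THF unmask the aryl ketone F3. LiAlH4 reduces the ketone, the lactone and the acetal carbon that ring opening sets free, with loss of menthol, to the tetraol F4, a mixture of carbinol epimers of 14. MsCl in pyridine at room temperature, now allowed to act at the benzylic positions, closes both ethers by ionisation and capture by the primary hydroxyls, and C8 and C8' steer both aryl groups exo to give 16.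

**Step 9.**
- After only one sulfonylation the second primary hydroxyl may close a 3,4-disubstituted tetrahydrofuran between C9 and C9'.
- Sulfonylation may spread to the benzylic positions and end in chloride capture.

The fallback never opens the rings, so no regiochemical choice arises. It sets out from 13 and comes back at 16, passing by 14 and 15. i-Bu2AlH (2.3 equiv, CH2Cl2, −78 °C) stops at the bis-lactol F5. Ionic reduction of both lactols through their oxocarbenium ions (Et3SiH, BF3·OEt2, CH2Cl2, −78 °C) then gives 16. Any acid-induced epimerisation at C7 or C7' runs towards the exo,exo form that is wanted.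

**Step 5.**
- Addition to the electron-rich aldehyde may be sluggish.
- The substrate-bound zinc alkoxide may erode catalyst control.
- Methyl transfer from zinc may compete.

The fallback forms the C7'–C8' bond from an alkenylzinc reagent, so the E-alkene is in place from the start. It sets out from 8 and comes back at 11, passing by 10 and step 6. TMSCl and imidazole (CH2Cl2, 0 °C) give the silyl ether F6. Syn hydroboration with Cy2BH (toluene, 0 °C to rt) gives the E-alkenylborane F7. Boron–zinc exchange with Me2Zn (−78 °C) gives the alkenyl(methyl)zinc F8. Amino-alcohol-catalysed addition to 4 with (+)-3-exo-morpholinoisoborneol (5 mol %, −10 °C), the antipode that serves the Re face, gives the mono-silylated enediol F9. Brief treatment with catalytic K2CO3 in MeOH at 0 °C removes the alkyl TMS ether to give 11.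

Further compounds
F1 | step 7 | tert-butyl{4-[bis(phenylthio)methyl]-2-methoxyphenoxy}dimethylsilane | COc1cc(C(Sc2ccccc2)Sc2ccccc2)ccc1O[Si](C)(C)C(C)(C)C
F2 | step 7 | trans,trans-lactone: (5S)-5-(d-menthyloxy)dihydrofuran-2(3H)-one with the ring B bis(phenylthio)methyl group on C4 (C8') and the ring C hydroxymethyl group on C3 (C8), carbinol C7 unassigned | O=C1O[C@H](O[C@H]2C[C@@H](C)CC[C@@H]2C(C)C)[C@@H](C(Sc2ccccc2)(Sc2ccccc2)c2ccc(O[Si](C)(C)C(C)(C)C)c(OC)c2)[C@@H]1C(O)c1cc(OC)c(O[Si](C(C)C)(C(C)C)C(C)C)c(OC)c1
F3 | step 7 | aryl ketone from F2 | O=C1O[C@H](O[C@H]2C[C@@H](C)CC[C@@H]2C(C)C)[C@@H](C(=O)c2ccc(O[Si](C)(C)C(C)(C)C)c(OC)c2)[C@@H]1C(O)c1cc(OC)c(O[Si](C(C)C)(C(C)C)C(C)C)c(OC)c1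
F4 | step 7 | (8S,8'S)-tetraol, mixture of epimers at C7 and C7' | OC[C@@H](C(O)c1cc(OC)c(O[Si](C(C)C)(C(C)C)C(C)C)c(OC)c1)[C@H](C(O)c1ccc(O[Si](C)(C)C(C)(C)C)c(OC)c1)CO
F5 | step 9 | bis-lactol of 13, anomeric centres unassigned | CC(C)(C)[Si](C)(C)Oc1ccc([C@@H]2OC(O)[C@@H]3[C@H]2C(O)O[C@H]3c2cc(OC)c(O[Si](C(C)C)(C(C)C)C(C)C)c(OC)c2)cc1OC
F6 | step 5 | trimethylsilyl ether of 8 | C#C[C@@H](O[Si](C)(C)C)c1cc(OC)c(O[Si](C(C)C)(C(C)C)C(C)C)c(OC)c1
F7 | step 5 | E-alkenyldicyclohexylborane from F6 | C1CCCCC1B(/C=C/[C@@H](O[Si](C)(C)C)c1cc(OC)c(O[Si](C(C)C)(C(C)C)C(C)C)c(OC)c1)C1CCCCC1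
F8 | step 5 | E-alkenyl(methyl)zinc from F7 | C[Zn]/C=C/[C@@H](O[Si](C)(C)C)c1cc(OC)c(O[Si](C(C)C)(C(C)C)C(C)C)c(OC)c1
F9 | step 5 | 11 with O7 as trimethylsilyl ether | CC(C)(C)[Si](C)(C)Oc1ccc([C@H](O)/C=C/[C@@H](O[Si](C)(C)C)c2cc(OC)c(O[Si](C(C)C)(C(C)C)C(C)C)c(OC)c2)cc1OC
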